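**Plan**
- Retrosynthesis first cuts the C4–C8 interflavanyl bond into a flavan-4-yl cation and C8 of (2R,3R)-dihydrorobinetin. The flavan-3,4-diol that supplies the cation is the NaBH4 reduction product of the same dihydroflavonol, so one protected dihydroflavonol serves both halves.
- Ring C of that dihydroflavonol is then cut at C2–C3. Its α-ketol unit O=C4–C3H(OH) is the acyloin isomer of a 3-hydroxy-2,3-dihydrobenzofuran-3-carbaldehyde, so ring C arises by enlargement of a five-membered O1–C2–C–C4a–C8a ring. This is possible because the carbinol carbon carries ring A with oxygen para (O7) and ortho (O1) to it, so it becomes a stabilised aryl ketone (C4) when C2 moves to the formyl carbon (C3).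
- The dihydrobenzofuran is cut at its C2–C3 bond (carbenoid C–H insertion) back to an aryldiazoacetate, made from methyl 2,4-dihydroxyphenylacetate and two equivalents of tris(benzyloxy)benzyl alcohol, which supplies ring B/C2 and the O7 protecting group.
- Forward order: etherification, diazo transfer, five-membered ring by C–H insertion, C3 hydroxylation, ester to aldehyde, ring enlargement to ring C, debenzylation, carbonyl reduction of one portion, acid-catalysed union of the two units.
- Stereochemistry: C2 from the chiral dirhodium catalyst; C3 from the chelate-controlled 1,2-shift, reinforced by the 2,3-trans thermodynamic preference; C4 of the upper unit from attack of the nucleophile anti to the 3-OH.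

Key step: step 7

Assumption: Rh2(R-PTTL)4 is taken to be the catalyst antipode that gives the (2S)-configured insertion product drawn; if the sense of induction is the opposite, Rh2(S-PTTL)4 is used instead.

**Step 1**
Reactants: 1 methyl 2-(2,4-dihydroxyphenyl)acetate; 2 [3,4,5-tris(benzyloxy)phenyl]methanol (2.2 equiv)
Product: 4 methyl 2-(2,4-bis{[3,4,5-tris(benzyloxy)phenyl]methoxy}phenyl)acetate, via 4-O-monoether 3 (not isolated)
Conditions: PPh3, DIAD, THF, 0 °C to rt
Reagents that add atoms: none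
Why: Mitsunobu etherification of both phenols with the primary benzylic alcohol should be clean because the arylacetate C–H is far less acidic than the phenols; the benzyl group on O2 is the future C2/ring B unit and the same group on O4 is a hydrogenolysable protecting group for the future O7.

**Step 2**
Reactants: 4 methyl 2-(2,4-bis{[3,4,5-tris(benzyloxy)phenyl]methoxy}phenyl)acetate
Product: 5 methyl 2-diazo-2-(2,4-bis{[3,4,5-tris(benzyloxy)phenyl]methoxy}phenyl)acetate
Conditions: 4-acetamidobenzenesulfonyl azide, DBU, MeCN, 0 °C to rt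
Reagents that add atoms: 4-acetamidobenzenesulfonyl azide, CC(=O)Nc1ccc(cc1)S(=O)(=O)N=[N+]=[N-]
Why: Regitz diazo transfer to the benzylic ester position of an arylacetate is the standard entry to donor/acceptor aryldiazoacetates.

**Step 3**
Reactants: 5 methyl 2-diazo-2-(2,4-bis{[3,4,5-tris(benzyloxy)phenyl]methoxy}phenyl)acetate
Product: 6 methyl (2S,3R)-2-[3,4,5-tris(benzyloxy)phenyl]-6-{[3,4,5-tris(benzyloxy)phenyl]methoxy}-2,3-dihydro-1-benzofuran-3-carboxylate (2,3-cis)
Conditions: Rh2(R-PTTL)4 (dirhodium tetrakis[N-phthaloyl-(R)-tert-leucinate], 1 mol %), toluene, −60 °C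
Reagents that add atoms: none
Why: Intramolecular 1,5 carbenoid C–H insertion into the ortho benzylic ether CH2 (activated by the adjacent oxygen and the electron-rich ring B) closes the five-membered ring; the chiral carboxylate ligands set C2, and the kinetic 2,3-cis relationship at C3 is of no consequence because C3 is made planar in step 4.

**Step 4**
Reactants: 6 methyl (2S,3R)-2-[3,4,5-tris(benzyloxy)phenyl]-6-{[3,4,5-tris(benzyloxy)phenyl]methoxy}-2,3-dihydro-1-benzofuran-3-carboxylate
Product: 8 methyl (2R,3S)-3-hydroxy-2-[3,4,5-tris(benzyloxy)phenyl]-6-{[3,4,5-tris(benzyloxy)phenyl]methoxy}-2,3-dihydro-1-benzofuran-3-carboxylate (OH trans to the 2-aryl group), via potassium ester enolate 7 (not isolated)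
Conditions: KN(SiMe3)2, THF, −78 °C; then 2-(phenylsulfonyl)-3-phenyloxaziridine, −78 °C; AcOH quench
Reagents that add atoms: 2-(phenylsulfonyl)-3-phenyloxaziridine, O=S(=O)(c1ccccc1)N1OC1c1ccccc1
Why: Davis enolate hydroxylation; the enolate cannot expel the ring A phenoxide because its π system is orthogonal to the endocyclic C2–O1 bond (the reverse of a 5-endo-trig closure), and it should take up oxygen on the face opposite the C2 aryl group, placing the new OH trans to that group.

**Step 5**
Reactants: 8 methyl (2R,3S)-3-hydroxy-2-[3,4,5-tris(benzyloxy)phenyl]-6-{[3,4,5-tris(benzyloxy)phenyl]methoxy}-2,3-dihydro-1-benzofuran-3-carboxylate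
Product: 9 (2R,3R)-3-(hydroxymethyl)-2-[3,4,5-tris(benzyloxy)phenyl]-6-{[3,4,5-tris(benzyloxy)phenyl]methoxy}-2,3-dihydro-1-benzofuran-3-ol
Conditions: LiAlH4, THF, 0 °C
Reagents that add atoms: none
Why: Hydride reduction of the ester to the primary alcohol leaves benzyl ethers and the tertiary alcohol untouched and changes no stereocentre.

**Step 6**
Reactants: 9 (2R,3R)-3-(hydroxymethyl)-2-[3,4,5-tris(benzyloxy)phenyl]-6-{[3,4,5-tris(benzyloxy)phenyl]methoxy}-2,3-dihydro-1-benzofuran-3-ol
Product: 10 (2R,3S)-3-hydroxy-2-[3,4,5-tris(benzyloxy)phenyl]-6-{[3,4,5-tris(benzyloxy)phenyl]methoxy}-2,3-dihydro-1-benzofuran-3-carbaldehyde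
Conditions: SO3·pyridine, DMSO, iPr2NEt, CH2Cl2, 0 °C; crude product taken on directly
Reagents that add atoms: none
Why: Parikh–Doering oxidation converts only the primary alcohol (the tertiary one cannot be oxidised) and, unlike periodinane or lead reagents, activated DMSO does not cleave the 1,2-diol.

**Step 7**
Reactants: 10 (2R,3S)-3-hydroxy-2-[3,4,5-tris(benzyloxy)phenyl]-6-{[3,4,5-tris(benzyloxy)phenyl]methoxy}-2,3-dihydro-1-benzofuran-3-carbaldehyde
Product: 11 (2R,3R)-3-hydroxy-2-[3,4,5-tris(benzyloxy)phenyl]-7-{[3,4,5-tris(benzyloxy)phenyl]methoxy}-2,3-dihydro-4H-chromen-4-one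
Conditions: Al(Ot-Bu)3 (0.3 equiv), toluene, 50 °C
Reagents that add atoms: none
Why: α-Ketol (acyloin) rearrangement with ring enlargement: the aluminium alkoxide of the tertiary alcohol chelates the formyl oxygen, the O–C–C=O unit becomes syn-periplanar, and C2 shifts with its bonding pair from the carbinol carbon to the formyl carbon while the carbinol carbon becomes the C4 carbonyl. The closest known reaction type is the Lewis-acid-mediated acyloin ring enlargement of 1-hydroxycycloalkane-1-carbaldehydes and 1-acylbenzocyclobutenols, in which the saturated ring carbon migrates and an aryl ketone results. Ring C is closed by this suprafacial 1,2-shift of carbon, the formyl carbon being inserted between C2 and the old C3 so that the five-membered dihydrofuran ring becomes the six-membered pyranone ring; no new polar ring closure is involved. C2 migrates with retention and keeps its configuration from step 3; the new C3 stereocentre is set by the chelate, which holds the C3–O bond in the plane of the nascent C4=O and delivers C2 to the formyl face that makes the 3-OH equatorial and trans to the 2-aryl group, which is also the thermodynamically preferred arrangement. The step needs migration of C2 in preference to the ring A carbon: this is secured by the α-oxygen on C2 and above all by the para-oxygenated ring A, which stays on the carbinol carbon and stabilises the developing aryl ketone, and because α-ketol shifts are reversible the conjugated 2,4-dioxygenated aryl ketone is the sink.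

**Step 8**
Reactants: 11 (2R,3R)-3-hydroxy-2-[3,4,5-tris(benzyloxy)phenyl]-7-{[3,4,5-tris(benzyloxy)phenyl]methoxy}-2,3-dihydro-4H-chromen-4-one
Product: 12 (2R,3R)-3,7-dihydroxy-2-(3,4,5-trihydroxyphenyl)-2,3-dihydro-4H-chromen-4-one ((+)-dihydrorobinetin)
Conditions: H2 (1 atm), Pd(OH)2/C, THF–MeOH, rt, stopped at full debenzylation
Reagents that add atoms: none
Why: Hydrogenolysis removes all seven benzylic ether groups (six O-benzyl groups and the O7 aryl-methyl group) under neutral conditions, which the vinylogous-ester-like C4 carbonyl and the two stereocentres should survive.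

**Step 9**
Reactants: 12 (2R,3R)-3,7-dihydroxy-2-(3,4,5-trihydroxyphenyl)-2,3-dihydro-4H-chromen-4-one (one portion)
Product: 13 (2R,3S,4R)-2-(3,4,5-trihydroxyphenyl)-3,4-dihydro-2H-chromene-3,4,7-triol (2,3-trans-3,4-trans flavan-3,4-diol)
Conditions: NaBH4 (excess), EtOH, 0 °C to rt; dilute AcOH work-up; used directly
Reagents that add atoms: none
Why: Borohydride reduction of a 2,3-trans dihydroflavonol is expected to deliver hydride so that the new 4-OH is trans to the 3-OH; either C4 epimer would serve, since both ionise to the same cation in step 10.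

**Step 10**
Reactants: 13 (2R,3S,4R)-2-(3,4,5-trihydroxyphenyl)-3,4-dihydro-2H-chromene-3,4,7-triol; 12 (2R,3R)-3,7-dihydroxy-2-(3,4,5-trihydroxyphenyl)-2,3-dihydro-4H-chromen-4-one (fourfold excess, remainder recovered)
Product: 15 (2R,3R)-3,7-dihydroxy-8-[(2R,3S,4S)-3,7-dihydroxy-2-(3,4,5-trihydroxyphenyl)-3,4-dihydro-2H-chromen-4-yl]-2-(3,4,5-trihydroxyphenyl)-2,3-dihydro-4H-chromen-4-one, via flavan-4-yl cation 14 (not isolated)
Conditions: 0.1 M aqueous HCl–1,4-dioxane, rt, under N2; separation on Sephadex LH-20 and by preparative HPLC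
Reagents that add atoms: none
Why: Acid-catalysed ionisation of the benzylic 4-OH gives the O7-stabilised flavan-4-yl cation, which should be captured in a Friedel–Crafts-type interflavanyl coupling by C8 of the dihydroflavonol (ortho to its 7-OH and ring oxygen, the usual site of substitution in 7-hydroxychroman-4-ones) on the face anti to the neighbouring 3-OH, giving the 3,4-trans (4α) configuration.

**Compound list**
1 | methyl 2-(2,4-dihydroxyphenyl)acetate | COC(=O)Cc1ccc(O)cc1O | starting material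
2 | [3,4,5-tris(benzyloxy)phenyl]methanol | OCc1cc(OCc2ccccc2)c(OCc2ccccc2)c(OCc2ccccc2)c1 | starting material
3 | methyl 2-(2-hydroxy-4-{[3,4,5-tris(benzyloxy)phenyl]methoxy}phenyl)acetate | COC(=O)Cc1ccc(OCc2cc(OCc3ccccc3)c(OCc3ccccc3)c(OCc3ccccc3)c2)cc1O | intermediate (not isolated)
4 | methyl 2-(2,4-bis{[3,4,5-tris(benzyloxy)phenyl]methoxy}phenyl)acetate | COC(=O)Cc1ccc(OCc2cc(OCc3ccccc3)c(OCc3ccccc3)c(OCc3ccccc3)c2)cc1OCc1cc(OCc2ccccc2)c(OCc2ccccc2)c(OCc2ccccc2)c1 | intermediate
5 | methyl 2-diazo-2-(2,4-bis{[3,4,5-tris(benzyloxy)phenyl]methoxy}phenyl)acetate | COC(=O)C(=[N+]=[N-])c1ccc(OCc2cc(OCc3ccccc3)c(OCc3ccccc3)c(OCc3ccccc3)c2)cc1OCc1cc(OCc2ccccc2)c(OCc2ccccc2)c(OCc2ccccc2)c1 | intermediate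
6 | methyl (2S,3R)-2-[3,4,5-tris(benzyloxy)phenyl]-6-{[3,4,5-tris(benzyloxy)phenyl]methoxy}-2,3-dihydro-1-benzofuran-3-carboxylate | C(c1cc(OCc2ccccc2)c(OCc2ccccc2)c(OCc2ccccc2)c1)Oc1ccc2c(c1)O[C@H](c1cc(OCc3ccccc3)c(OCc3ccccc3)c(OCc3ccccc3)c1)[C@@H]2C(=O)OC | intermediate
7 | potassium enolate of ester 6 | C(c1cc(OCc2ccccc2)c(OCc2ccccc2)c(OCc2ccccc2)c1)Oc1ccc2c(c1)O[C@H](c1cc(OCc3ccccc3)c(OCc3ccccc3)c(OCc3ccccc3)c1)C2=C([O-])OC.[K+] | intermediate (not isolated)
8 | methyl (2R,3S)-3-hydroxy-2-[3,4,5-tris(benzyloxy)phenyl]-6-{[3,4,5-tris(benzyloxy)phenyl]methoxy}-2,3-dihydro-1-benzofuran-3-carboxylate | C(c1cc(OCc2ccccc2)c(OCc2ccccc2)c(OCc2ccccc2)c1)Oc1ccc2c(c1)O[C@H](c1cc(OCc3ccccc3)c(OCc3ccccc3)c(OCc3ccccc3)c1)[C@]2(O)C(=O)OC | intermediate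
9 | (2R,3R)-3-(hydroxymethyl)-2-[3,4,5-tris(benzyloxy)phenyl]-6-{[3,4,5-tris(benzyloxy)phenyl]methoxy}-2,3-dihydro-1-benzofuran-3-ol | C(c1cc(OCc2ccccc2)c(OCc2ccccc2)c(OCc2ccccc2)c1)Oc1ccc2c(c1)O[C@H](c1cc(OCc3ccccc3)c(OCc3ccccc3)c(OCc3ccccc3)c1)[C@]2(O)CO | intermediate
10 | (2R,3S)-3-hydroxy-2-[3,4,5-tris(benzyloxy)phenyl]-6-{[3,4,5-tris(benzyloxy)phenyl]methoxy}-2,3-dihydro-1-benzofuran-3-carbaldehyde | C(c1cc(OCc2ccccc2)c(OCc2ccccc2)c(OCc2ccccc2)c1)Oc1ccc2c(c1)O[C@H](c1cc(OCc3ccccc3)c(OCc3ccccc3)c(OCc3ccccc3)c1)[C@]2(O)C=O | intermediate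
11 | (2R,3R)-3-hydroxy-2-[3,4,5-tris(benzyloxy)phenyl]-7-{[3,4,5-tris(benzyloxy)phenyl]methoxy}-2,3-dihydro-4H-chromen-4-one | C(c1cc(OCc2ccccc2)c(OCc2ccccc2)c(OCc2ccccc2)c1)Oc1ccc2c(c1)O[C@H](c1cc(OCc3ccccc3)c(OCc3ccccc3)c(OCc3ccccc3)c1)[C@@H](O)C2=O | intermediate
12 | (2R,3R)-3,7-dihydroxy-2-(3,4,5-trihydroxyphenyl)-2,3-dihydro-4H-chromen-4-one | O=C1c2ccc(O)cc2O[C@H](c2cc(O)c(O)c(O)c2)[C@H]1O | intermediate
13 | (2R,3S,4R)-2-(3,4,5-trihydroxyphenyl)-3,4-dihydro-2H-chromene-3,4,7-triol | Oc1ccc2c(c1)O[C@H](c1cc(O)c(O)c(O)c1)[C@@H](O)[C@@H]2O | intermediate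
14 | (2R,3S)-3,7-dihydroxy-2-(3,4,5-trihydroxyphenyl)-3,4-dihydro-2H-chromen-4-ylium (flavan-4-yl cation) | Oc1ccc2c(c1)O[C@H](c1cc(O)c(O)c(O)c1)[C@@H](O)[CH+]2 | intermediate (not isolated)
15 | (2R,3R)-3,7-dihydroxy-8-[(2R,3S,4S)-3,7-dihydroxy-2-(3,4,5-trihydroxyphenyl)-3,4-dihydro-2H-chromen-4-yl]-2-(3,4,5-trihydroxyphenyl)-2,3-dihydro-4H-chromen-4-one | O=C1c2ccc(O)c([C@@H]3c4ccc(O)cc4O[C@H](c4cc(O)c(O)c(O)c4)[C@H]3O)c2O[C@H](c2cc(O)c(O)c(O)c2)[C@H]1O | target

**Count**
Total step count: 10. Longest linear sequence: 10 steps (from 1).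

**Steps most likely to fail**

Step 10. The cation may be consumed by self-condensation with ring A of unreacted diol, attack may occur at C6 instead of C8 of the dihydroflavonol, and acid may equilibrate the interflavanyl bond, leaving little of the 4α→8 dimer. Fallback: setting out from 13, acid-catalysed thiolysis with phenylmethanethiol (AcOH, rt) should give the stable (2R,3R,4R)-4-(benzylsulfanyl)-2-(3,4,5-trihydroxyphenyl)-3,4-dihydro-2H-chromene-3,7-diol F1. Slow addition of this thioether to an excess of 12 and AgBF4 in THF at 0 °C releases the same cation by thiophilic activation under neutral conditions and in low stationary concentration, and the sequence comes back to the route at 15.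

Step 7. The ring A carbon may shift in competition with C2, the aluminium alkoxide may mediate Tishchenko-type dimerisation of the aldehyde, and C2 may epimerise through Lewis-acid ionisation of the C2–O1 bond. Fallback: setting out from 10, silylation of the tertiary alcohol (Et3SiOTf, 2,6-lutidine, CH2Cl2, −78 °C) gives (2R,3S)-3-(triethylsilyloxy)-2-[3,4,5-tris(benzyloxy)phenyl]-6-{[3,4,5-tris(benzyloxy)phenyl]methoxy}-2,3-dihydro-1-benzofuran-3-carbaldehyde F2. The organoaluminium-promoted 1,2-shift of α-silyloxy aldehydes with silyl transfer (MeAl(OAr)2, Ar = 4-bromo-2,6-di-tert-butylphenyl, CH2Cl2, −78 °C) then gives (2R,3R)-3-(triethylsilyloxy)-2-[3,4,5-tris(benzyloxy)phenyl]-7-{[3,4,5-tris(benzyloxy)phenyl]methoxy}-2,3-dihydro-4H-chromen-4-one F3. HF·pyridine removes the silyl group and the sequence comes back to the route at 11. This replaces the chelated alkoxide shift by a non-chelated silyloxy-aldehyde rearrangement at low temperature, with no free alkoxide or aluminium alkoxide present.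

Step 3. Enantiofacial discrimination in the C–H insertion may be insufficient, and carbene dimerisation may compete. Fallback: resolution in place of catalyst control. Setting out from 9 of insufficient enantiomeric purity, acylation of the primary alcohol with (S)-2-methoxy-2-phenylacetic acid (EDC, DMAP, CH2Cl2) gives diastereomeric esters, from which [(2R,3R)-3-hydroxy-2-[3,4,5-tris(benzyloxy)phenyl]-6-{[3,4,5-tris(benzyloxy)phenyl]methoxy}-2,3-dihydro-1-benzofuran-3-yl]methyl (2S)-2-methoxy-2-phenylacetate F4 is separated by chromatography or crystallisation. Saponification (LiOH, THF–H2O) comes back to the route at enantiopure 9.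

**Further compounds**
F1 | step 10 | (2R,3R,4R)-4-(benzylsulfanyl)-2-(3,4,5-trihydroxyphenyl)-3,4-dihydro-2H-chromene-3,7-diol | Oc1ccc2c(c1)O[C@H](c1cc(O)c(O)c(O)c1)[C@@H](O)[C@@H]2SCc1ccccc1
F2 | step 7 | (2R,3S)-3-(triethylsilyloxy)-2-[3,4,5-tris(benzyloxy)phenyl]-6-{[3,4,5-tris(benzyloxy)phenyl]methoxy}-2,3-dihydro-1-benzofuran-3-carbaldehyde | C(c1cc(OCc2ccccc2)c(OCc2ccccc2)c(OCc2ccccc2)c1)Oc1ccc2c(c1)O[C@H](c1cc(OCc3ccccc3)c(OCc3ccccc3)c(OCc3ccccc3)c1)[C@]2(O[Si](CC)(CC)CC)C=O
F3 | step 7 | (2R,3R)-3-(triethylsilyloxy)-2-[3,4,5-tris(benzyloxy)phenyl]-7-{[3,4,5-tris(benzyloxy)phenyl]methoxy}-2,3-dihydro-4H-chromen-4-one | C(c1cc(OCc2ccccc2)c(OCc2ccccc2)c(OCc2ccccc2)c1)Oc1ccc2c(c1)O[C@H](c1cc(OCc3ccccc3)c(OCc3ccccc3)c(OCc3ccccc3)c1)[C@@H](O[Si](CC)(CC)CC)C2=O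
F4 | step 3 | [(2R,3R)-3-hydroxy-2-[3,4,5-tris(benzyloxy)phenyl]-6-{[3,4,5-tris(benzyloxy)phenyl]methoxy}-2,3-dihydro-1-benzofuran-3-yl]methyl (2S)-2-methoxy-2-phenylacetate | C(c1cc(OCc2ccccc2)c(OCc2ccccc2)c(OCc2ccccc2)c1)Oc1ccc2c(c1)O[C@H](c1cc(OCc3ccccc3)c(OCc3ccccc3)c(OCc3ccccc3)c1)[C@]2(O)COC(=O)[C@@H](OC)c1ccccc1
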